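By 5.00 h the north-east run holds twice the target of the west run, and the recipes differ in reagent, charged at 1.06 and 0.460 of the starting material.

the same everywhere: starting material 0.050 M; free catalyst 0.50 mM; impurity 0.21 mM
- west: reagent 0.023 M; second substrate 0.010 M (fed, over 30 min); run made earlier
- north-east: reagent 0.053 M; second substrate 0.010 M (fed, over 30 min); run made earlier
- flask: reagent 0.0350 M; second substrate 0.0100 M (fed, over 30 min); time 5.0 h

| run | time / h | target / % | starting material / % |
|---|---|---|---|
| west | 1.00 | 8.0 | 94.7 |
| west | 2.00 | 10.9 | 90.8 |
| west | 3.00 | 14.7 | 85.1 |
| west | 4.00 | 17.0 | 82.0 |
| west | 5.00 | 20.0 | 81.5 |
| north-east | 0.417 | 8.3 | 95.2 |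
| north-east | 1.33 | 17.3 | 84.0 |
| north-east | 2.50 | 28.4 | 72.2 |
| north-east | 4.00 | 37.0 | 63.7 |
| north-east | 5.00 | 41.0 | 57.4 |

(each reading ± 1 percentage point)

- the earlier runs were read with a standard deviation of 1 percentage point

1. the species that holds most of what was charged as starting material, at 5.0 h (target / starting material)
2. the largest share itself, whichever of these holds it, in percent of the starting material charged

I read the last row of each run, taking target to form at a rate proportional to starting material, reagent and catalyst at work. The exposure is then the logarithm of the fraction of reagent left over the fraction of starting material left, divided by the difference of the two charges in fractions of the starting material. The west row gives 0.643 and the north-east row 0.643, so one exposure serves both.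

The catalyst at work is a supposition that these runs cannot test, since both charge the same: I take impurity to bind free catalyst one to one in a fast step, which leaves 58.0 %. I call this the working share, the catalyst charge less the impurity, as a fraction of the catalyst charge.

The flask has the same catalyst and impurity and is asked at the time of those rows, so I carry over the same working share and exposure, while its reagent, the limiting reagent at 0.700 of the starting material, gives 29.0 % target and leaves 71.0 % starting material.

The forecast says starting material at 71 %, within 68 % to 74 %: “Starting material clearly holds most”.

The flask gives starting material at 70.6 %, with target at 29.4 %.

    second substrate + free catalyst → spent catalyst B (k = 0.00135 /M/s)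
    free catalyst + impurity → spent catalyst A (k = 234 /M/s)
    starting material + reagent + free catalyst → free catalyst + target (k = 3.04 /M²/s)
    second substrate + reagent + free catalyst → free catalyst + second product (k = 4.89 /M²/s)

In the flask at 0.500 h, impurity stands at 0 % and the catalyst stands as 57.3 % free catalyst, 42.0 % spent catalyst A and 0.681 % spent catalyst B, so free catalyst is a little less than my working share of 58.0 %. At 5.00 h the flask holds 48.8 % free catalyst, 42.0 % spent catalyst A and 9.21 % spent catalyst B.

A neighbour flask charged with 1.3 × 10⁻⁴ M of free catalyst has less of it than of impurity, so its working share reckons to 0 %, with 38.1 % of the impurity over. Computed, that neighbour keeps >99.9 % of its starting material and 38 % of its impurity.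

Readings and results were computed for substances that don't exist; noise was put on by code.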